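**Retrosynthetic overview**

- Numbering: ring C1 (angeloyloxy), C2=C3 (C3 methyl), C4 (acetoxy), C5, C6; chain C7 (methyl), C8, C9 (acetoxy), C10=C11. The strategy rests on the fact that the open-chain C6/C7 pair and the 1,3-related C9 carbinol fit into one δ-lactone (C1 as carbonyl, C6, C7, C8, C9 and the C9 oxygen), whose ring relays configuration from C9 to C7 to C6.
- Late stage: the cyclohexene is closed last at C2=C3 by ring-closing metathesis of a C1 vinyl ketone with the C3 isopropenyl group. Luche reduction then sets C1, the angelate is installed, PMB at C4 is exchanged for acetate, and C9 is inverted and acetylated in one Mitsunobu step.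
- Key disconnection: C7–CH3 and C5–C6 are made in one flask by adding Me2CuLi to the (S)-dihydropyranone 7 and trapping the enolate with the C3–C5 triflate 15, which brings C4.
- Fragments: 7 comes from 3-methylbut-2-enal (allylboration, acryloylation, ring-closing metathesis); 15 comes from (R)-2,3-O-isopropylideneglyceraldehyde.
- Ring order: the dihydropyranone is formed first (step 3) and opened in step 12; the cyclohexene is formed second (step 15).

Key step: step 11

Remark: the allylboration catalyst is defined by the face it must attack (Si face of 1); (S)-TRIP is taken to be that antipode, by analogy with the sense known for aryl and alkenyl aldehydes.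

**Route**

Step 1
Reactants: 1 3-methylbut-2-enal; 2 allylboronic acid pinacol ester
Product: 4 (4S)-6-methylhepta-1,5-dien-4-ol, via homoallyl pinacol borate 3 (not isolated)
Conditions: (S)-3,3′-bis(2,4,6-triisopropylphenyl)-1,1′-binaphthyl-2,2′-diyl hydrogen phosphate ((S)-TRIP, 5 mol %), 4 Å MS, toluene, −30 °C; then aq NaHCO3
Reagents that add atoms: none
Why: Chiral-phosphoric-acid-catalysed allylboration through a chair Zimmerman–Traxler transition state in which the catalyst should direct allyl to the Si face of the aldehyde, setting C9 as S, the epimer the trans-directing lactone requires.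

Step 2
Reactants: 4 (4S)-6-methylhepta-1,5-dien-4-ol; 5 acryloyl chloride
Product: 6 (4S)-6-methylhepta-1,5-dien-4-yl prop-2-enoate
Conditions: Et3N, DMAP (cat.), CH2Cl2, −20 → 0 °C
Reagents that add atoms: none
Why: Base-mediated O-acylation of a secondary alcohol that leaves the carbinol centre untouched.

Step 3
Reactants: 6 (4S)-6-methylhepta-1,5-dien-4-yl prop-2-enoate
Product: 7 (6S)-6-(2-methylprop-1-en-1-yl)-5,6-dihydro-2H-pyran-2-one
Conditions: second-generation Grubbs catalyst RuCl2(=CHPh)(PCy3)(H2IMes) (3 mol %), CH2Cl2 (0.01 M), 40 °C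
Reagents that add atoms: none
Why: Ring-closing metathesis of the acrylate with the terminal allyl alkene closes the six-membered enoate, while the trisubstituted isobutenyl alkene should be too hindered to compete.

Step 4
Reactants: 8 (R)-2,3-O-isopropylideneglyceraldehyde
Product: 9 1-[(4R)-2,2-dimethyl-1,3-dioxolan-4-yl]ethan-1-ol (both carbinol epimers)
Conditions: MeMgBr, Et2O, −78 → 0 °C; then H2O/aq NH4Cl
Reagents that add atoms: methylmagnesium bromide, C[Mg]Br
Why: Grignard addition to the aldehyde; the new carbinol centre is removed in the next step, so its configuration does not matter.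

Step 5
Reactants: 9 1-[(4R)-2,2-dimethyl-1,3-dioxolan-4-yl]ethan-1-ol
Product: 10 1-[(4R)-2,2-dimethyl-1,3-dioxolan-4-yl]ethan-1-one
Conditions: Dess–Martin periodinane, NaHCO3, CH2Cl2, 0 °C → rt
Reagents that add atoms: none
Why: Buffered Dess–Martin oxidation gives the methyl ketone under non-enolising conditions, so the α-alkoxy centre should stay intact.

Step 6
Reactants: 10 1-[(4R)-2,2-dimethyl-1,3-dioxolan-4-yl]ethan-1-one
Product: 11 (4S)-2,2-dimethyl-4-(prop-1-en-2-yl)-1,3-dioxolane
Conditions: Ph3PCH3Br, KOt-Bu, THF, 0 °C (ylide pre-formed); then 10, −78 → 0 °C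
Reagents that add atoms: methyltriphenylphosphonium bromide, C[P+](c1ccccc1)(c1ccccc1)c1ccccc1.[Br-]
Why: Wittig methylenation with a pre-formed non-stabilised ylide at low temperature converts the ketone into the isopropenyl group (C3 with its methyl) faster than the α-centre can enolise; the descriptor changes to S only through priority change.

Step 7
Reactants: 11 (4S)-2,2-dimethyl-4-(prop-1-en-2-yl)-1,3-dioxolane
Product: 12 (2S)-3-methylbut-3-ene-1,2-diol
Conditions: Dowex 50WX8 (H+ form), MeOH–H2O (9:1), rt; filter, concentrate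
Reagents that add atoms: none
Why: Acid-catalysed acetonide hydrolysis on a resin avoids aqueous extraction of the water-soluble diol and does not touch the stereocentre.

Step 8
Reactants: 12 (2S)-3-methylbut-3-ene-1,2-diol
Product: 13 (4S)-2-(4-methoxyphenyl)-4-(prop-1-en-2-yl)-1,3-dioxolane (both acetal epimers)
Conditions: 4-MeOC6H4CH(OMe)2, PPTS (cat.), CH2Cl2, rt
Reagents that add atoms: 4-methoxybenzaldehyde dimethyl acetal, COc1ccc(C(OC)OC)cc1
Why: Acid-catalysed transacetalisation gives the five-membered p-methoxybenzylidene acetal of the 1,2-diol; the acetal carbon is lost as a stereocentre in the next step.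

Step 9
Reactants: 13 (4S)-2-(4-methoxyphenyl)-4-(prop-1-en-2-yl)-1,3-dioxolane
Product: 14 (2S)-2-[(4-methoxybenzyl)oxy]-3-methylbut-3-en-1-ol
Conditions: i-Bu2AlH (3 equiv), CH2Cl2, −78 → 0 °C; aq KNaC4H4O6
Reagents that add atoms: none
Why: Regioselective reductive opening of the arylidene acetal: aluminium binds the less hindered primary oxygen, the acetal bond to that oxygen breaks and hydride reduces the oxocarbenium ion, leaving PMB on the secondary (C4) oxygen.

Step 10
Reactants: 14 (2S)-2-[(4-methoxybenzyl)oxy]-3-methylbut-3-en-1-ol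
Product: 15 (2S)-2-[(4-methoxybenzyl)oxy]-3-methylbut-3-en-1-yl trifluoromethanesulfonate
Conditions: Tf2O, 2,6-lutidine, CH2Cl2, −78 °C; cold work-up, used at once
Reagents that add atoms: trifluoromethanesulfonic anhydride, O=S(=O)(OS(=O)(=O)C(F)(F)F)C(F)(F)F
Why: O-sulfonylation of the primary alcohol with a hindered base gives the primary triflate without touching C4.

Step 11
Reactants: 7 (6S)-6-(2-methylprop-1-en-1-yl)-5,6-dihydro-2H-pyran-2-one; 15 (2S)-2-[(4-methoxybenzyl)oxy]-3-methylbut-3-en-1-yl trifluoromethanesulfonate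
Product: 18 (3S,4R,6S)-3-{(2R)-2-[(4-methoxybenzyl)oxy]-3-methylbut-3-en-1-yl}-4-methyl-6-(2-methylprop-1-en-1-yl)tetrahydro-2H-pyran-2-one, via lithium dimethylcuprate 16 (not isolated), via lithium lactone enolate 17 (not isolated)
Conditions: CuI, MeLi (2 equiv), Et2O, 0 °C; 7, −78 → −40 °C; then 15 (1.5 equiv) in THF, −78 → −20 °C; aq NH4Cl/NH4OH
Reagents that add atoms: methyllithium, [Li]C
Why: Me2CuLi forms a π-complex with the enoate of 7 and transfers methyl to C7 by oxidative addition and reductive elimination, leaving lithium enolate 17, whose C6 then displaces the primary triflate of 15 in an SN2 reaction; the closest known reaction type is the trans-selective cuprate conjugate addition to 6-substituted 5,6-dihydro-2H-pyran-2-ones followed by trans-selective alkylation of the lactone enolate. No ring is closed; the bonds formed are C7–CH3 and C5–C6. C7 is set by the ring: in the half-chair of 7 the isobutenyl group on C9 is pseudo-equatorial, and stereoelectronically preferred axial attack places methyl anti to it (4,6-trans). C6 is set by that new methyl, which sits pseudo-axial next to the enolate carbon and blocks one face, so the electrophile enters anti to it (3,4-trans); C4 arrives intact in 15 and C9 is untouched. The step needs 1,3-trans addition followed by 1,2-trans alkylation, both secured by the conformational bias of the six-membered lactone and not by a chiral reagent. It also needs 1,4-addition to outrun substitution at the allylic C9–O bond, which the much more electrophilic enoate should ensure at −78 °C with only a slight excess of cuprate.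

Step 12
Reactants: 18 (3S,4R,6S)-3-{(2R)-2-[(4-methoxybenzyl)oxy]-3-methylbut-3-en-1-yl}-4-methyl-6-(2-methylprop-1-en-1-yl)tetrahydro-2H-pyran-2-one
Product: 19 (2S,3R,5S)-5-hydroxy-N-methoxy-2-{(2R)-2-[(4-methoxybenzyl)oxy]-3-methylbut-3-en-1-yl}-N,3,7-trimethyloct-6-enamide
Conditions: MeNHOMe·HCl, i-PrMgCl, THF, −20 → 0 °C; aq NH4Cl; used at once
Reagents that add atoms: N,O-dimethylhydroxylamine hydrochloride, CNOC.Cl
Why: Aminolysis of the lactone by the magnesium amide of N,O-dimethylhydroxylamine (Weinreb amide formation) opens the ring without a strong Lewis acid that could ionise the allylic C9–O bond and without epimerising C6.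

Step 13
Reactants: 19 (2S,3R,5S)-5-hydroxy-N-methoxy-2-{(2R)-2-[(4-methoxybenzyl)oxy]-3-methylbut-3-en-1-yl}-N,3,7-trimethyloct-6-enamide
Product: 20 (2S,3R,5S)-5-[(tert-butyldimethylsilyl)oxy]-N-methoxy-2-{(2R)-2-[(4-methoxybenzyl)oxy]-3-methylbut-3-en-1-yl}-N,3,7-trimethyloct-6-enamide
Conditions: TBSOTf, 2,6-lutidine, CH2Cl2, −78 °C
Reagents that add atoms: tert-butyldimethylsilyl trifluoromethanesulfonate, CC(C)(C)[Si](C)(C)OS(=O)(=O)C(F)(F)F
Why: Fast low-temperature silylation caps the C9 hydroxyl before it can relactonise and protects it through the Grignard, reduction and acylation steps.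

Step 14
Reactants: 20 (2S,3R,5S)-5-[(tert-butyldimethylsilyl)oxy]-N-methoxy-2-{(2R)-2-[(4-methoxybenzyl)oxy]-3-methylbut-3-en-1-yl}-N,3,7-trimethyloct-6-enamide
Product: 22 (4S,5R,7S)-7-[(tert-butyldimethylsilyl)oxy]-4-{(2R)-2-[(4-methoxybenzyl)oxy]-3-methylbut-3-en-1-yl}-5,9-dimethyldeca-1,8-dien-3-one, via magnesium hemiaminal chelate 21 (not isolated)
Conditions: CH2=CHMgBr (3 equiv), THF, −78 → 0 °C; inverse quench into cold 1 M aq HCl/Et2O
Reagents that add atoms: vinylmagnesium bromide, C=C[Mg]Br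
Why: Weinreb ketone synthesis, in which the chelated tetrahedral adduct survives until the acidic quench so that only one vinyl group adds, and the acidic inverse quench keeps the liberated hydroxylamine from adding to the vinyl ketone.

Step 15
Reactants: 22 (4S,5R,7S)-7-[(tert-butyldimethylsilyl)oxy]-4-{(2R)-2-[(4-methoxybenzyl)oxy]-3-methylbut-3-en-1-yl}-5,9-dimethyldeca-1,8-dien-3-one
Product: 23 (4R,6S)-6-{(2R,4S)-4-[(tert-butyldimethylsilyl)oxy]-6-methylhept-5-en-2-yl}-4-[(4-methoxybenzyl)oxy]-3-methylcyclohex-2-en-1-one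
Conditions: second-generation Hoveyda–Grubbs catalyst RuCl2(=CH-C6H4-2-O-i-Pr)(H2IMes) (5–10 mol %), toluene (0.005 M), 80 °C
Reagents that add atoms: none
Why: Ring-closing metathesis of the vinyl ketone with the 1,1-disubstituted C3 alkene forms the C2=C3 bond of the six-membered enone, the kinetically preferred ring size over closure onto the more hindered C10=C11 alkene.

Step 16
Reactants: 23 (4R,6S)-6-{(2R,4S)-4-[(tert-butyldimethylsilyl)oxy]-6-methylhept-5-en-2-yl}-4-[(4-methoxybenzyl)oxy]-3-methylcyclohex-2-en-1-one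
Product: 24 (1S,4R,6S)-6-{(2R,4S)-4-[(tert-butyldimethylsilyl)oxy]-6-methylhept-5-en-2-yl}-4-[(4-methoxybenzyl)oxy]-3-methylcyclohex-2-en-1-ol
Conditions: NaBH4, CeCl3·7H2O, MeOH, −78 → −40 °C
Reagents that add atoms: none
Why: Luche 1,2-reduction in which hydride adds axially to the half-chair with the C6 chain equatorial and the C4 ether pseudo-axial, i.e. on the face opposite the C4 oxygen, giving the equatorial C1 alcohol trans to the C6 chain and cis to the C4 oxygen (1S).

Step 17
Reactants: 24 (1S,4R,6S)-6-{(2R,4S)-4-[(tert-butyldimethylsilyl)oxy]-6-methylhept-5-en-2-yl}-4-[(4-methoxybenzyl)oxy]-3-methylcyclohex-2-en-1-ol; 25 angelic acid, (2Z)-2-methylbut-2-enoic acid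
Product: 27 (1S,4R,6S)-6-{(2R,4S)-4-[(tert-butyldimethylsilyl)oxy]-6-methylhept-5-en-2-yl}-4-[(4-methoxybenzyl)oxy]-3-methylcyclohex-2-en-1-yl (2Z)-2-methylbut-2-enoate, via angelic trichlorobenzoic mixed anhydride 26 (not isolated)
Conditions: 25, 2,4,6-Cl3C6H2COCl, Et3N, toluene, rt; then 24, toluene, 75 °C
Reagents that add atoms: none
Why: Yamaguchi-type esterification through the mixed anhydride acylates the hindered allylic alcohol at the angeloyl carbonyl without a nucleophilic catalyst, the condition under which the Z-enoate should not isomerise to the tiglate; C1 is not touched.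

Step 18
Reactants: 27 (1S,4R,6S)-6-{(2R,4S)-4-[(tert-butyldimethylsilyl)oxy]-6-methylhept-5-en-2-yl}-4-[(4-methoxybenzyl)oxy]-3-methylcyclohex-2-en-1-yl (2Z)-2-methylbut-2-enoate
Product: 28 (1S,4R,6S)-6-{(2R,4S)-4-[(tert-butyldimethylsilyl)oxy]-6-methylhept-5-en-2-yl}-4-hydroxy-3-methylcyclohex-2-en-1-yl (2Z)-2-methylbut-2-enoate
Conditions: DDQ (1.2 equiv), CH2Cl2/pH 7 buffer (10:1), 0 °C
Reagents that add atoms: none
Why: Oxidative PMB cleavage by hydride abstraction from the electron-rich benzylic position and hydrolysis of the oxocarbenium ion frees the C4 hydroxyl, with limited oxidant and low temperature guarding against over-oxidation of the new allylic alcohol.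

Step 19
Reactants: 28 (1S,4R,6S)-6-{(2R,4S)-4-[(tert-butyldimethylsilyl)oxy]-6-methylhept-5-en-2-yl}-4-hydroxy-3-methylcyclohex-2-en-1-yl (2Z)-2-methylbut-2-enoate
Product: 29 (1S,4R,6S)-4-acetoxy-6-{(2R,4S)-4-[(tert-butyldimethylsilyl)oxy]-6-methylhept-5-en-2-yl}-3-methylcyclohex-2-en-1-yl (2Z)-2-methylbut-2-enoate
Conditions: Ac2O, pyridine, DMAP (cat.), CH2Cl2, 0 °C → rt
Reagents that add atoms: acetic anhydride, CC(=O)OC(C)=O
Why: DMAP-catalysed acetylation of the secondary allylic alcohol proceeds with retention at C4.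

Step 20
Reactants: 29 (1S,4R,6S)-4-acetoxy-6-{(2R,4S)-4-[(tert-butyldimethylsilyl)oxy]-6-methylhept-5-en-2-yl}-3-methylcyclohex-2-en-1-yl (2Z)-2-methylbut-2-enoate
Product: 30 (1S,4R,6S)-4-acetoxy-6-[(2R,4S)-4-hydroxy-6-methylhept-5-en-2-yl]-3-methylcyclohex-2-en-1-yl (2Z)-2-methylbut-2-enoate
Conditions: HF·pyridine, pyridine, THF, 0 °C → rt
Reagents that add atoms: none
Why: Buffered fluoride-mediated desilylation removes the TBS ether without cleaving or migrating the two allylic esters and without ionising the C9 allylic alcohol.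

Step 21
Reactants: 30 (1S,4R,6S)-4-acetoxy-6-[(2R,4S)-4-hydroxy-6-methylhept-5-en-2-yl]-3-methylcyclohex-2-en-1-yl (2Z)-2-methylbut-2-enoate
Product: 32 (1S,4R,6S)-4-acetoxy-6-[(2R,4R)-4-acetoxy-6-methylhept-5-en-2-yl]-3-methylcyclohex-2-en-1-yl (2Z)-2-methylbut-2-enoate, via alkoxyphosphonium acetate 31 (not isolated)
Conditions: PPh3, DIAD, AcOH, toluene, −20 → 0 °C
Reagents that add atoms: acetic acid, CC(=O)O
Why: Mitsunobu esterification, in which acetate displaces the C9 alkoxyphosphonium group by SN2 with inversion, converts 9S into the required 9R and installs the second acetate in the same step.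

**Compound list**

1 | 3-methylbut-2-enal | CC(C)=CC=O | starting material
2 | allylboronic acid pinacol ester | C=CCB1OC(C)(C)C(C)(C)O1 | starting material
3 | 4,4,5,5-tetramethyl-2-{[(4S)-6-methylhepta-1,5-dien-4-yl]oxy}-1,3,2-dioxaborolane | C=CC[C@@H](C=C(C)C)OB1OC(C)(C)C(C)(C)O1 | intermediate
4 | (4S)-6-methylhepta-1,5-dien-4-ol | C=CC[C@@H](C=C(C)C)O | intermediate
5 | acryloyl chloride | C=CC(Cl)=O | starting material
6 | (4S)-6-methylhepta-1,5-dien-4-yl prop-2-enoate | C=CC[C@@H](C=C(C)C)OC(=O)C=C | intermediate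
7 | (6S)-6-(2-methylprop-1-en-1-yl)-5,6-dihydro-2H-pyran-2-one | O=C1C=CC[C@@H](C=C(C)C)O1 | intermediate
8 | (R)-2,3-O-isopropylideneglyceraldehyde | O=C[C@H]1COC(C)(C)O1 | starting material
9 | 1-[(4R)-2,2-dimethyl-1,3-dioxolan-4-yl]ethan-1-ol (both carbinol epimers) | CC(O)[C@H]1COC(C)(C)O1 | intermediate
10 | 1-[(4R)-2,2-dimethyl-1,3-dioxolan-4-yl]ethan-1-one | CC(=O)[C@H]1COC(C)(C)O1 | intermediate
11 | (4S)-2,2-dimethyl-4-(prop-1-en-2-yl)-1,3-dioxolane | C=C(C)[C@H]1COC(C)(C)O1 | intermediate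
12 | (2S)-3-methylbut-3-ene-1,2-diol | C=C(C)[C@H](O)CO | intermediate
13 | (4S)-2-(4-methoxyphenyl)-4-(prop-1-en-2-yl)-1,3-dioxolane (both acetal epimers) | C=C(C)[C@H]1COC(c2ccc(OC)cc2)O1 | intermediate
14 | (2S)-2-[(4-methoxybenzyl)oxy]-3-methylbut-3-en-1-ol | C=C(C)[C@H](OCc1ccc(OC)cc1)CO | intermediate
15 | (2S)-2-[(4-methoxybenzyl)oxy]-3-methylbut-3-en-1-yl trifluoromethanesulfonate | C=C(C)[C@H](OCc1ccc(OC)cc1)COS(=O)(=O)C(F)(F)F | intermediate
16 | lithium dimethylcuprate | [Li+].C[Cu-]C | intermediate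
17 | lithium (4R,6S)-4-methyl-6-(2-methylprop-1-en-1-yl)-5,6-dihydro-4H-pyran-2-olate | [Li+].[O-]C1=C[C@H](C)C[C@@H](C=C(C)C)O1 | intermediate
18 | (3S,4R,6S)-3-{(2R)-2-[(4-methoxybenzyl)oxy]-3-methylbut-3-en-1-yl}-4-methyl-6-(2-methylprop-1-en-1-yl)tetrahydro-2H-pyran-2-one | O=C1[C@@H](C[C@@H](OCc2ccc(OC)cc2)C(C)=C)[C@H](C)C[C@@H](C=C(C)C)O1 | intermediate
19 | (2S,3R,5S)-5-hydroxy-N-methoxy-2-{(2R)-2-[(4-methoxybenzyl)oxy]-3-methylbut-3-en-1-yl}-N,3,7-trimethyloct-6-enamide | CON(C)C(=O)[C@@H](C[C@@H](OCc1ccc(OC)cc1)C(C)=C)[C@H](C)C[C@@H](C=C(C)C)O | intermediate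
20 | (2S,3R,5S)-5-[(tert-butyldimethylsilyl)oxy]-N-methoxy-2-{(2R)-2-[(4-methoxybenzyl)oxy]-3-methylbut-3-en-1-yl}-N,3,7-trimethyloct-6-enamide | CON(C)C(=O)[C@@H](C[C@@H](OCc1ccc(OC)cc1)C(C)=C)[C@H](C)C[C@@H](C=C(C)C)O[Si](C)(C)C(C)(C)C | intermediate
21 | bromomagnesium alkoxide of the vinyl adduct of Weinreb amide 20 (tetrahedral hemiaminal, new carbon unassigned) | C=CC(O[Mg]Br)(N(C)OC)[C@@H](C[C@@H](OCc1ccc(OC)cc1)C(C)=C)[C@H](C)C[C@@H](C=C(C)C)O[Si](C)(C)C(C)(C)C | intermediate
22 | (4S,5R,7S)-7-[(tert-butyldimethylsilyl)oxy]-4-{(2R)-2-[(4-methoxybenzyl)oxy]-3-methylbut-3-en-1-yl}-5,9-dimethyldeca-1,8-dien-3-one | C=CC(=O)[C@@H](C[C@@H](OCc1ccc(OC)cc1)C(C)=C)[C@H](C)C[C@@H](C=C(C)C)O[Si](C)(C)C(C)(C)C | intermediate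
23 | (4R,6S)-6-{(2R,4S)-4-[(tert-butyldimethylsilyl)oxy]-6-methylhept-5-en-2-yl}-4-[(4-methoxybenzyl)oxy]-3-methylcyclohex-2-en-1-one | O=C1C=C(C)[C@H](OCc2ccc(OC)cc2)C[C@H]1[C@H](C)C[C@@H](C=C(C)C)O[Si](C)(C)C(C)(C)C | intermediate
24 | (1S,4R,6S)-6-{(2R,4S)-4-[(tert-butyldimethylsilyl)oxy]-6-methylhept-5-en-2-yl}-4-[(4-methoxybenzyl)oxy]-3-methylcyclohex-2-en-1-ol | O[C@@H]1C=C(C)[C@H](OCc2ccc(OC)cc2)C[C@H]1[C@H](C)C[C@@H](C=C(C)C)O[Si](C)(C)C(C)(C)C | intermediate
25 | angelic acid, (2Z)-2-methylbut-2-enoic acid | C/C=C(/C)C(=O)O | starting material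
26 | (2Z)-2-methylbut-2-enoic 2,4,6-trichlorobenzoic anhydride | C/C=C(/C)C(=O)OC(=O)c1c(Cl)cc(Cl)cc1Cl | intermediate
27 | (1S,4R,6S)-6-{(2R,4S)-4-[(tert-butyldimethylsilyl)oxy]-6-methylhept-5-en-2-yl}-4-[(4-methoxybenzyl)oxy]-3-methylcyclohex-2-en-1-yl (2Z)-2-methylbut-2-enoate | C/C=C(/C)C(=O)O[C@@H]1C=C(C)[C@H](OCc2ccc(OC)cc2)C[C@H]1[C@H](C)C[C@@H](C=C(C)C)O[Si](C)(C)C(C)(C)C | intermediate
28 | (1S,4R,6S)-6-{(2R,4S)-4-[(tert-butyldimethylsilyl)oxy]-6-methylhept-5-en-2-yl}-4-hydroxy-3-methylcyclohex-2-en-1-yl (2Z)-2-methylbut-2-enoate | C/C=C(/C)C(=O)O[C@@H]1C=C(C)[C@H](O)C[C@H]1[C@H](C)C[C@@H](C=C(C)C)O[Si](C)(C)C(C)(C)C | intermediate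
29 | (1S,4R,6S)-4-acetoxy-6-{(2R,4S)-4-[(tert-butyldimethylsilyl)oxy]-6-methylhept-5-en-2-yl}-3-methylcyclohex-2-en-1-yl (2Z)-2-methylbut-2-enoate | C/C=C(/C)C(=O)O[C@@H]1C=C(C)[C@H](OC(C)=O)C[C@H]1[C@H](C)C[C@@H](C=C(C)C)O[Si](C)(C)C(C)(C)C | intermediate
30 | (1S,4R,6S)-4-acetoxy-6-[(2R,4S)-4-hydroxy-6-methylhept-5-en-2-yl]-3-methylcyclohex-2-en-1-yl (2Z)-2-methylbut-2-enoate | C/C=C(/C)C(=O)O[C@@H]1C=C(C)[C@H](OC(C)=O)C[C@H]1[C@H](C)C[C@@H](C=C(C)C)O | intermediate
31 | triphenylphosphonium ether of the C9 oxygen of 30, acetate salt | C/C=C(/C)C(=O)O[C@@H]1C=C(C)[C@H](OC(C)=O)C[C@H]1[C@H](C)C[C@@H](C=C(C)C)O[P+](c1ccccc1)(c1ccccc1)c1ccccc1.CC(=O)[O-] | intermediate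
32 | (1S,4R,6S)-4-acetoxy-6-[(2R,4R)-4-acetoxy-6-methylhept-5-en-2-yl]-3-methylcyclohex-2-en-1-yl (2Z)-2-methylbut-2-enoate (CNP0417294.1) | C/C=C(/C)C(=O)O[C@@H]1C=C(C)[C@H](OC(C)=O)C[C@H]1[C@H](C)C[C@H](C=C(C)C)OC(C)=O | target

**Step count**

Total: 21 steps. Longest linear sequence: 18 steps (8 → 15 in steps 4–10, then steps 11–21).

**Steps most likely to fail**

1. Step 11. The enolate left after methyl transfer is aggregated with methylcopper and may be too weak a nucleophile for a β-branched, β-alkoxy primary triflate. Simple protonation on work-up, E2 elimination of the triflate through its activated C4–H, methyl transfer from residual cuprate to the triflate, or substitution at the allylic C9–O bond could then compete with C-alkylation. Fallback, setting out from 7 and 15 and returning at 18: the two bond formations are separated. Me2CuLi in Et2O at −78 °C followed by an NH4Cl quench should give (4R,6S)-4-methyl-6-(2-methylprop-1-en-1-yl)tetrahydro-2H-pyran-2-one F1, which is isolated. LiN(i-Pr)2 in THF at −78 °C then regenerates the enolate as the copper-free lithium species 17, which is alkylated with 15 anti to the C7 methyl to give 18. No organocopper remains to consume the triflate, and the discrete lithium enolate is the more reactive nucleophile.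

2. Step 21. The C9 alkoxyphosphonium ion is allylic with a dimethyl-substituted terminus. Ionisation to the allyl cation (loss of configuration), SN2′ attack at C11 or elimination to the C8–C11 diene could therefore erode clean inversion. Fallback, setting out from 30 and returning at 32: the centre is reset by oxidation and reagent-controlled reduction. Dess–Martin periodinane should give (1S,4R,6S)-4-acetoxy-3-methyl-6-[(2R)-6-methyl-4-oxohept-5-en-2-yl]cyclohex-2-en-1-yl (2Z)-2-methylbut-2-enoate F5. Corey–Bakshi–Shibata reduction with the (S)-methyl oxazaborolidine and catecholborane in toluene at −78 °C, with the alkenyl group as the large substituent, should then deliver (1S,4R,6S)-4-acetoxy-6-[(2R,4R)-4-hydroxy-6-methylhept-5-en-2-yl]-3-methylcyclohex-2-en-1-yl (2Z)-2-methylbut-2-enoate F6. Acetylation (Ac2O, pyridine, DMAP) gives 32.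

3. Step 15. Both reacting alkenes are poor metathesis partners, an electron-poor vinyl ketone and a hindered 1,1-disubstituted alkene next to the C4 ether. Slow initiation, catalyst decay, or closure onto the C10=C11 alkene with loss of isobutene (seven-membered enone) could compete. Fallback, setting out from 20 and returning at 23: the metathesis is run on an allylic alcohol instead of an enone. i-Bu2AlH in THF at −78 °C should reduce the Weinreb amide to (2S,3R,5S)-5-[(tert-butyldimethylsilyl)oxy]-2-{(2R)-2-[(4-methoxybenzyl)oxy]-3-methylbut-3-en-1-yl}-3,7-dimethyloct-6-enal F2, used crude to avoid epimerisation at C6. CH2=CHMgBr then gives (4S,5R,7S)-7-[(tert-butyldimethylsilyl)oxy]-4-{(2R)-2-[(4-methoxybenzyl)oxy]-3-methylbut-3-en-1-yl}-5,9-dimethyldeca-1,8-dien-3-ol F3 as a C1 epimer mixture. Its electron-rich monosubstituted alkene initiates readily, and ring-closing metathesis with RuCl2(=CHPh)(PCy3)(H2IMes) gives (4R,6S)-6-{(2R,4S)-4-[(tert-butyldimethylsilyl)oxy]-6-methylhept-5-en-2-yl}-4-[(4-methoxybenzyl)oxy]-3-methylcyclohex-2-en-1-ol F4 (both C1 epimers). Oxidation with Dess–Martin periodinane converges both epimers on enone 23.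

**Further compounds**

F1 | step 11 | (4R,6S)-4-methyl-6-(2-methylprop-1-en-1-yl)tetrahydro-2H-pyran-2-one | O=C1C[C@H](C)C[C@@H](C=C(C)C)O1
F2 | step 15 | (2S,3R,5S)-5-[(tert-butyldimethylsilyl)oxy]-2-{(2R)-2-[(4-methoxybenzyl)oxy]-3-methylbut-3-en-1-yl}-3,7-dimethyloct-6-enal | O=C[C@@H](C[C@@H](OCc1ccc(OC)cc1)C(C)=C)[C@H](C)C[C@@H](C=C(C)C)O[Si](C)(C)C(C)(C)C
F3 | step 15 | (4S,5R,7S)-7-[(tert-butyldimethylsilyl)oxy]-4-{(2R)-2-[(4-methoxybenzyl)oxy]-3-methylbut-3-en-1-yl}-5,9-dimethyldeca-1,8-dien-3-ol (both C3 epimers) | C=CC(O)[C@@H](C[C@@H](OCc1ccc(OC)cc1)C(C)=C)[C@H](C)C[C@@H](C=C(C)C)O[Si](C)(C)C(C)(C)C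
F4 | step 15 | (4R,6S)-6-{(2R,4S)-4-[(tert-butyldimethylsilyl)oxy]-6-methylhept-5-en-2-yl}-4-[(4-methoxybenzyl)oxy]-3-methylcyclohex-2-en-1-ol (both C1 epimers) | OC1C=C(C)[C@H](OCc2ccc(OC)cc2)C[C@H]1[C@H](C)C[C@@H](C=C(C)C)O[Si](C)(C)C(C)(C)C
F5 | step 21 | (1S,4R,6S)-4-acetoxy-3-methyl-6-[(2R)-6-methyl-4-oxohept-5-en-2-yl]cyclohex-2-en-1-yl (2Z)-2-methylbut-2-enoate | C/C=C(/C)C(=O)O[C@@H]1C=C(C)[C@H](OC(C)=O)C[C@H]1[C@H](C)CC(=O)C=C(C)C
F6 | step 21 | (1S,4R,6S)-4-acetoxy-6-[(2R,4R)-4-hydroxy-6-methylhept-5-en-2-yl]-3-methylcyclohex-2-en-1-yl (2Z)-2-methylbut-2-enoate | C/C=C(/C)C(=O)O[C@@H]1C=C(C)[C@H](OC(C)=O)C[C@H]1[C@H](C)C[C@H](C=C(C)C)O
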